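**Retrosynthetic overview**
- The target is reached by desilylation of its O13-silyl ether. That ether comes from one flask in which non-8-enylmagnesium bromide adds to a 5-pentyl-4-silyloxy-oxolane-2-carbaldehyde (C9–C10) and the resulting alkoxide is acylated by tetradecanoyl chloride (ester C–O).
- Feature: with the chain numbered C1 (vinyl CH2) to C19 (pentyl CH3), C10–C15 carries oxygen on C10, C11, C13 and C14 and a CH2 at C12. This is the C1–C6 chain of 3-deoxy-D-glucose, and the ester carbinol C10 is the sugar aldehyde carbon, next to the ring oxygen on C11 (ring O–C11–C12–C13–C14) that can chelate magnesium.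
- The aldehyde comes from a 2,5-anhydro sugar dimethyl acetal, made by acid methanolysis of a 5-mesylate (O2 attacks C5 with inversion, setting C14). The mesylate comes from diacetone-D-glucose by C3 deoxygenation and tosylate–cuprate extension at C6.
- Ring order: only one ring of the target is made, the oxolane, in step 7; the sugar furanose and dioxolane rings are opened on the way.

Key step: step 11

Remark on the chemistry: D-glucose enters as its commercial bis-acetonide, and O13 is carried as a tert-butyldiphenylsilyl (TBDPS) ether, because the acetal next to the ring oxygen needs aqueous TFA for hydrolysis, which a smaller silyl ether would not be expected to survive reliably.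

**Route**

Step 1
Reactants: 1 1,2:5,6-di-O-isopropylidene-α-D-glucofuranose (diacetone-D-glucose)
Product: 3 1,2:5,6-di-O-isopropylidene-3-O-[(methylsulfanyl)carbonothioyl]-α-D-glucofuranose (S-methyl xanthate), via sodium xanthate salt 2 (not isolated)
Conditions: NaH, imidazole (cat.), THF, 0 °C to rt; CS2; MeI
Reagents that add atoms: carbon disulfide, S=C=S; iodomethane, CI
Why: Xanthate formation (first half of a Barton–McCombie deoxygenation): the C3 alkoxide adds to CS2 and the dithiocarbonate salt is S-methylated, with both acetonides and all stereocentres untouched.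

Step 2
Reactants: 3 S-methyl xanthate of diacetone-D-glucose
Product: 4 3-deoxy-1,2:5,6-di-O-isopropylidene-α-D-ribo-hexofuranose
Conditions: Bu3SnH, AIBN (cat.), toluene, reflux
Reagents that add atoms: none
Why: Barton–McCombie radical deoxygenation: the stannyl radical adds to C=S, β-scission releases the secondary C3 radical, and hydrogen transfer from Bu3SnH leaves the CH2 that becomes C12.

Step 3
Reactants: 4 3-deoxy-1,2:5,6-di-O-isopropylidene-α-D-ribo-hexofuranose
Product: 5 3-deoxy-1,2-O-isopropylidene-α-D-ribo-hexofuranose (5,6-diol)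
Conditions: AcOH/H2O (3:1), rt
Reagents that add atoms: none
Why: Chemoselective acetal hydrolysis: the terminal 5,6-dioxolane is cleaved by dilute acetic acid much faster than the cis-fused 1,2-acetonide, which stays to mask O2 and the anomeric carbon.

Step 4
Reactants: 5 3-deoxy-1,2-O-isopropylidene-α-D-ribo-hexofuranose
Product: 6 3-deoxy-1,2-O-isopropylidene-6-O-(4-methylbenzenesulfonyl)-α-D-ribo-hexofuranose
Conditions: TsCl (1.1 equiv), pyridine, CH2Cl2, −10 to 0 °C
Reagents that add atoms: 4-methylbenzenesulfonyl chloride, Cc1ccc(cc1)S(=O)(=O)Cl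
Why: Regioselective sulfonylation: the primary O6–H reacts with TsCl at low temperature well ahead of the secondary O5–H, and C5 is not touched.

Step 5
Reactants: 6 3-deoxy-1,2-O-isopropylidene-6-O-tosyl-α-D-ribo-hexofuranose
Product: 7 6-C-butyl-3,6-dideoxy-1,2-O-isopropylidene-α-D-ribo-hexofuranose, i.e. (1R)-1-[(3aR,5S,6aR)-2,2-dimethyltetrahydrofuro[2,3-d][1,3]dioxol-5-yl]hexan-1-ol
Conditions: Bu2CuLi (4 equiv, from n-BuLi and CuI), Et2O, −40 to −20 °C; aq. NH4Cl
Reagents that add atoms: n-butyllithium, CCCC[Li] (used as lithium dibutylcuprate, [Li+].CCCC[Cu-]CCCC)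
Why: SN2 coupling of a Gilman cuprate with the primary tosylate forms C15–C16 and completes the pentyl chain; one equivalent of cuprate is spent on the free O5–H, and the C5–O bond and its configuration are not involved.

Step 6
Reactants: 7 6-C-butyl-3,6-dideoxy-1,2-O-isopropylidene-α-D-ribo-hexofuranose
Product: 8 6-C-butyl-3,6-dideoxy-1,2-O-isopropylidene-5-O-methanesulfonyl-α-D-ribo-hexofuranose
Conditions: MsCl, Et3N, CH2Cl2, 0 °C
Reagents that add atoms: methanesulfonyl chloride, CS(=O)(=O)Cl
Why: O-Sulfonylation turns O5 into a leaving group with retention at C5, since only the O–H bond reacts.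

Step 7
Reactants: 8 6-C-butyl-3,6-dideoxy-1,2-O-isopropylidene-5-O-methanesulfonyl-α-D-ribo-hexofuranose
Product: 10 (2S,3S,5R)-5-(dimethoxymethyl)-2-pentyloxolan-3-ol, via open-chain dimethyl acetal mesylate 9 (not isolated)
Conditions: HCl (0.3 M in MeOH), reflux; then NaHCO3
Reagents that add atoms: methanol, CO
Why: Acid methanolysis ring contraction to a 2,5-anhydro sugar: the 1,2-acetonide is exchanged for the open-chain dimethyl acetal, whose freed O2–H displaces the C5 mesylate by intramolecular SN2 (5-exo-tet), closing the oxolane and inverting C5 to the (S)-configured C14, while C11 and C13 keep the configurations of glucose C2 and C4.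

Step 8
Reactants: 10 (2S,3S,5R)-5-(dimethoxymethyl)-2-pentyloxolan-3-ol
Product: 11 tert-butyl{[(2S,3S,5R)-5-(dimethoxymethyl)-2-pentyloxolan-3-yl]oxy}diphenylsilane
Conditions: TBDPSCl, imidazole, DMAP (cat.), DMF, 40 °C
Reagents that add atoms: tert-butyl(chloro)diphenylsilane, CC(C)(C)[Si](Cl)(c1ccccc1)c1ccccc1
Why: Silyl ether formation at the only free hydroxyl; TBDPS is chosen because it should withstand the aqueous TFA of step 9 and is inert and non-chelating toward the Grignard reagent and MgBr2.

Step 9
Reactants: 11 TBDPS ether of the oxolane dimethyl acetal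
Product: 12 (2R,4S,5S)-4-[(tert-butyldiphenylsilyl)oxy]-5-pentyloxolane-2-carbaldehyde
Conditions: TFA/H2O (4:1), CH2Cl2, 0 °C; toluene azeotrope; used crude at once
Reagents that add atoms: water, O
Why: Acid-catalysed acetal hydrolysis through the oxocarbenium ion, slowed by the α ring oxygen and therefore run in aqueous TFA, which the TBDPS ether should tolerate; the cold acidic medium and immediate use guard C11 against epimerisation.

Step 10
Reactants: 13 9-bromonon-1-ene
Product: 14 non-8-enylmagnesium bromide (titrated solution in Et2O)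
Conditions: Mg, I2 (cat.), Et2O, reflux
Reagents that add atoms: magnesium, [Mg]
Why: Grignard reagent formation by insertion of magnesium into the primary C–Br bond; the distant terminal alkene cannot cyclise in a favourable ring size and stays intact.

Step 11
Reactants: 12 (2R,4S,5S)-4-[(tert-butyldiphenylsilyl)oxy]-5-pentyloxolane-2-carbaldehyde; 14 non-8-enylmagnesium bromide; 15 tetradecanoyl chloride
Product: 17 (1R)-1-[(2R,4S,5S)-4-[(tert-butyldiphenylsilyl)oxy]-5-pentyloxolan-2-yl]dec-9-en-1-yl tetradecanoate, via bromomagnesium alkoxide 16 (not isolated)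
Conditions: MgBr2·OEt2 (2 equiv), CH2Cl2, −78 °C; 14 (1.3 equiv, Et2O), −78 to −20 °C; then 15 (2.5 equiv), DMAP (0.3 equiv), −20 to 0 °C
Reagents that add atoms: none
Why: MgBr2 binds the aldehyde oxygen and the ring oxygen on C11 in a five-membered chelate that holds C10=O syn-periplanar to the C11–O bond, and the Grignard carbon adds to C10 from the face flanked by H-11 rather than by the ring CH2 (C12), forming C9–C10 and the bromomagnesium alkoxide 16. Without work-up this alkoxide attacks tetradecanoyl chloride (DMAP-assisted nucleophilic acyl substitution) and forms the ester C–O bond, so two bonds are made in one flask and no ring is closed. The closest known reaction type is the Cram-chelate Grignard addition to α-alkoxy (oxolane-2-) aldehydes combined with in-situ acylation of the magnesium alkoxide. The one new stereocentre, C10, is controlled by C11 through the chelate and should come out R, that is threo to the ring oxygen. The step needs chelation control to win over the open Felkin–Anh transition state, which would give the erythro C10 epimer; this is secured by the α ring oxygen as the only good donor near the carbonyl (the bulky silyl ether on O13 does not coordinate), by pre-complexation with MgBr2·OEt2 and by the weakly coordinating CH2Cl2/Et2O medium at −78 °C. The small excess of Grignard reagent is consumed by the excess acyl chloride, and the silyl ether and terminal alkene are inert.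

Step 12
Reactants: 17 O13-TBDPS ether of the target
Product: 18 (1R)-1-[(2R,4S,5S)-4-hydroxy-5-pentyloxolan-2-yl]dec-9-en-1-yl tetradecanoate (target)
Conditions: TBAF, AcOH (1:1), THF, rt to 40 °C
Reagents that add atoms: none
Why: Fluoride-induced Si–O cleavage frees O13–H, with acetic acid buffering so that the C10 ester is not attacked; acyl migration is excluded because the ester-bearing side chain and O13 lie on opposite faces of the oxolane.

**Compound list**
1 | 1,2:5,6-di-O-isopropylidene-α-D-glucofuranose | CC1(C)O[C@H]2O[C@H]([C@H]3COC(C)(C)O3)[C@H](O)[C@H]2O1 | starting material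
2 | sodium O-(1,2:5,6-di-O-isopropylidene-α-D-glucofuranos-3-yl) carbonodithioate | CC1(C)O[C@H]2O[C@H]([C@H]3COC(C)(C)O3)[C@H](OC(=S)[S-])[C@H]2O1.[Na+] | intermediate
3 | 1,2:5,6-di-O-isopropylidene-3-O-[(methylsulfanyl)carbonothioyl]-α-D-glucofuranose | CC1(C)O[C@H]2O[C@H]([C@H]3COC(C)(C)O3)[C@H](OC(=S)SC)[C@H]2O1 | intermediate
4 | 3-deoxy-1,2:5,6-di-O-isopropylidene-α-D-ribo-hexofuranose | CC1(C)O[C@H]2O[C@H]([C@H]3COC(C)(C)O3)C[C@H]2O1 | intermediate
5 | 3-deoxy-1,2-O-isopropylidene-α-D-ribo-hexofuranose | CC1(C)O[C@H]2O[C@H]([C@H](O)CO)C[C@H]2O1 | intermediate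
6 | 3-deoxy-1,2-O-isopropylidene-6-O-(4-methylbenzenesulfonyl)-α-D-ribo-hexofuranose | CC1(C)O[C@H]2O[C@H]([C@H](O)COS(=O)(=O)c3ccc(C)cc3)C[C@H]2O1 | intermediate
7 | (1R)-1-[(3aR,5S,6aR)-2,2-dimethyltetrahydrofuro[2,3-d][1,3]dioxol-5-yl]hexan-1-ol | CC1(C)O[C@H]2O[C@H]([C@H](O)CCCCC)C[C@H]2O1 | intermediate
8 | (1R)-1-[(3aR,5S,6aR)-2,2-dimethyltetrahydrofuro[2,3-d][1,3]dioxol-5-yl]hexyl methanesulfonate | CC1(C)O[C@H]2O[C@H]([C@H](OS(C)(=O)=O)CCCCC)C[C@H]2O1 | intermediate
9 | (2R,4S,5R)-2,4-dihydroxy-1,1-dimethoxydecan-5-yl methanesulfonate | COC(OC)[C@H](O)C[C@H](O)[C@H](OS(C)(=O)=O)CCCCC | intermediate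
10 | (2S,3S,5R)-5-(dimethoxymethyl)-2-pentyloxolan-3-ol | COC(OC)[C@H]1C[C@H](O)[C@H](CCCCC)O1 | intermediate
11 | tert-butyl{[(2S,3S,5R)-5-(dimethoxymethyl)-2-pentyloxolan-3-yl]oxy}diphenylsilane | COC(OC)[C@H]1C[C@H](O[Si](c2ccccc2)(c2ccccc2)C(C)(C)C)[C@H](CCCCC)O1 | intermediate
12 | (2R,4S,5S)-4-[(tert-butyldiphenylsilyl)oxy]-5-pentyloxolane-2-carbaldehyde | O=C[C@H]1C[C@H](O[Si](c2ccccc2)(c2ccccc2)C(C)(C)C)[C@H](CCCCC)O1 | intermediate
13 | 9-bromonon-1-ene | C=CCCCCCCCBr | starting material
14 | non-8-enylmagnesium bromide | C=CCCCCCCC[Mg]Br | intermediate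
15 | tetradecanoyl chloride | CCCCCCCCCCCCCC(=O)Cl | starting material
16 | bromomagnesium (1R)-1-[(2R,4S,5S)-4-[(tert-butyldiphenylsilyl)oxy]-5-pentyloxolan-2-yl]dec-9-en-1-olate | C=CCCCCCCC[C@@H](O[Mg]Br)[C@H]1C[C@H](O[Si](c2ccccc2)(c2ccccc2)C(C)(C)C)[C@H](CCCCC)O1 | intermediate
17 | (1R)-1-[(2R,4S,5S)-4-[(tert-butyldiphenylsilyl)oxy]-5-pentyloxolan-2-yl]dec-9-en-1-yl tetradecanoate | C=CCCCCCCC[C@@H](OC(=O)CCCCCCCCCCCCC)[C@H]1C[C@H](O[Si](c2ccccc2)(c2ccccc2)C(C)(C)C)[C@H](CCCCC)O1 | intermediate
18 | (1R)-1-[(2R,4S,5S)-4-hydroxy-5-pentyloxolan-2-yl]dec-9-en-1-yl tetradecanoate | C=CCCCCCCC[C@@H](OC(=O)CCCCCCCCCCCCC)[C@H]1C[C@H](O)[C@H](CCCCC)O1 | target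

**Step count**
Total: 12 steps. Longest linear sequence: 11 steps (steps 1–9, 11 and 12); step 10 is the side branch.

**Steps most likely to fail**

Step 11. Facial selectivity may erode if the open Felkin–Anh pathway competes with the chelate, and acylation of the hindered magnesium alkoxide may stall. The fallback sets out from aldehyde 12 and separates the two events. Grignard reagent 14 is added in Et2O and the mixture is worked up to give the carbinol as a C10-epimer mixture F1. Oxidation with Dess–Martin periodinane gives the ketone F2. Reduction with LiBH(s-Bu)3 in THF at −78 °C should follow the Felkin–Anh polar model (bulky, non-chelating hydride anti to the ring C–O bond) and give the threo alcohol F3. Esterification of F3 with tetradecanoyl chloride 15, pyridine and DMAP in CH2Cl2 comes back to the route at 17.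

Step 7. Ring closure may be slow because the mesylate rests mainly as methyl furanosides, and solvolysis or ionisation at C5, now flanked by an alkyl chain, may compete with the O2 attack. The fallback sets out from diol 5 and contracts the ring before the chain is extended, on the classical 6-acyloxy substrate type. Selective 6-O-benzoylation (BzCl, pyridine, −30 °C) gives the benzoate F4, and mesylation gives the 5-mesylate F5. Methanolic HCl at reflux should give the ring-contracted benzoate F6, which is not isolated but debenzoylated with NaOMe in MeOH to the diol F7. Selective tosylation of the primary hydroxyl (TsCl, pyridine, 0 °C) gives the tosylate F8. Excess Bu2CuLi then installs the butyl group and comes back to the route at 10.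

Step 9. The deactivated acetal may hydrolyse slowly, so that the silyl ether is partly lost before conversion is complete. The fallback sets out from hydroxy acetal 10 and changes the order of events. The unprotected acetal is hydrolysed with aqueous HCl in THF, where no silyl ether is at risk, to the hydroxy aldehyde F9. Silylation of F9 (TBDPSCl, imidazole, DMF, 0 °C to rt) comes back to the route at 12.

**Further compounds**
F1 | step 11 | 1-[(2R,4S,5S)-4-[(tert-butyldiphenylsilyl)oxy]-5-pentyloxolan-2-yl]dec-9-en-1-ol, mixture of C10 epimers | C=CCCCCCCCC(O)[C@H]1C[C@H](O[Si](c2ccccc2)(c2ccccc2)C(C)(C)C)[C@H](CCCCC)O1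
F2 | step 11 | 1-[(2R,4S,5S)-4-[(tert-butyldiphenylsilyl)oxy]-5-pentyloxolan-2-yl]dec-9-en-1-one | C=CCCCCCCCC(=O)[C@H]1C[C@H](O[Si](c2ccccc2)(c2ccccc2)C(C)(C)C)[C@H](CCCCC)O1
F3 | step 11 | (1R)-1-[(2R,4S,5S)-4-[(tert-butyldiphenylsilyl)oxy]-5-pentyloxolan-2-yl]dec-9-en-1-ol | C=CCCCCCCC[C@@H](O)[C@H]1C[C@H](O[Si](c2ccccc2)(c2ccccc2)C(C)(C)C)[C@H](CCCCC)O1
F4 | step 7 | 6-O-benzoyl-3-deoxy-1,2-O-isopropylidene-α-D-ribo-hexofuranose | CC1(C)O[C@H]2O[C@H]([C@H](O)COC(=O)c3ccccc3)C[C@H]2O1
F5 | step 7 | 6-O-benzoyl-3-deoxy-1,2-O-isopropylidene-5-O-methanesulfonyl-α-D-ribo-hexofuranose | CC1(C)O[C@H]2O[C@H]([C@H](OS(C)(=O)=O)COC(=O)c3ccccc3)C[C@H]2O1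
F6 | step 7 | [(2S,3S,5R)-5-(dimethoxymethyl)-3-hydroxyoxolan-2-yl]methyl benzoate | COC(OC)[C@H]1C[C@H](O)[C@H](COC(=O)c2ccccc2)O1
F7 | step 7 | (2S,3S,5R)-5-(dimethoxymethyl)-2-(hydroxymethyl)oxolan-3-ol | COC(OC)[C@H]1C[C@H](O)[C@H](CO)O1
F8 | step 7 | [(2S,3S,5R)-5-(dimethoxymethyl)-3-hydroxyoxolan-2-yl]methyl 4-methylbenzenesulfonate | COC(OC)[C@H]1C[C@H](O)[C@H](COS(=O)(=O)c2ccc(C)cc2)O1
F9 | step 9 | (2R,4S,5S)-4-hydroxy-5-pentyloxolane-2-carbaldehyde | O=C[C@H]1C[C@H](O)[C@H](CCCCC)O1
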